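The readings stem from a simulated flask on assumed constants; noise was put on by code.

Read the beta run as a ladder of times, fastest first, and carry its middle rung over to the new flask.

- beta: left-handed substrate 0.24 M; right-handed substrate 0.24 M; gas 7.5 mM (held); free catalyst 19 mol%; racemization catalyst 1.9 mol%; run made earlier
- flask: left-handed substrate 0.12 M; gas 7.5 mM (held); free catalyst 19 mol%; racemization catalyst 1.9 mol%; right-handed substrate 0.12 M; time 30 h

beta run (percent of the left-handed substrate and right-handed substrate together charged)

| time / h | left-handed product / % | right-handed product / % |
|---|---|---|
| 2.00 | 3.9 | 0.8 |
| 4.00 | 7.7 | 0.9 |
| 5.00 | 10.0 | 0.6 |
| 8.00 | 15.2 | 1.8 |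
| 10.0 | 18.3 | 2.7 |

(each reading ± 0.3 percentage points)

- free catalyst is single-handed; left-handed substrate and right-handed substrate are mirror images of each other, charged as a racemate, each of them at the stated concentration
- at the start none of the gas is in solution
- an excess is the difference of the two amounts in percent of their sum
- an excess is below zero if the other one leads
- no earlier run changes the charge of free catalyst; that part of a forecast is a guess
- no earlier run changes the charge of racemization catalyst; that part of a forecast is a guess

* left-handed product and right-handed product together, in percent of the left-handed substrate and right-handed substrate charged together, at 30 h
* excess of left-handed product over right-handed product in the product at 30 h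
* whether the exchange between left-handed substrate and right-handed substrate keeps pace with the reaction: how far the product's excess at 30 h gets from its value without exchange to its value with instant exchange (above 80% keeps pace, below 20% hardly takes part, else lags behind)

- On the first rung stands the making of product: in beta, left-handed product climbs from 3.9% at 2.00 h to 18.3% at 10.0 h on a nearly straight line, so I read the making as steady over that span, and this line does not tell me whether the exchange between the two substrates takes part.
- On the next rung stands the excess of the product: right-handed product goes from 0.6% at 5.00 h to 2.7% at 10.0 h, a factor of 4.50, where a steady source from zero gives 2.00, so I read right-handed product as growing out of left-handed product, the racemization of the product.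
- I take new product as left-handed and replace its spread of ages by the mean age, which for steady making is half the elapsed time; beta at 10.0 h shows an excess of 74.3% at a mean age of 5.00 h, which gives an erosion constant of 0.0595 h⁻¹, the first-order rate at which the excess falls with the age of the product, a reading that carries the scatter of 0.3 percentage points, and a halving time of 11.7 h.
- On the slowest rung, beta's pace uses up the charge in 47.6 h, which is longer than the 30 h asked here, while the halving time is shorter.
- For the new flask, a mean age of 15.0 h gives me an excess of 41.0%; averaging properly over steady making gives 46.6%, so the shortcut costs 5.6 points, and I expect a value between the two, but I give no yield of my own, since no run tells me how the pace follows the charge.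
- The forecast says 30%, 76% and keeps pace, on the grounds of “a selectivity of roughly 8”, so its excess stands above mine.
- The flask gives 69.1%, an excess of 39.9%, and keeps pace, with 98% of the way covered.

    partner + free catalyst + left-handed substrate → free catalyst + left-handed product (k = 15.8 M⁻² min⁻¹)
    partner + free catalyst + right-handed substrate → free catalyst + right-handed product (k = 0.109 M⁻² min⁻¹)
    left-handed substrate + racemization catalyst ⇌ right-handed substrate + racemization catalyst, rate k3*[racemization catalyst]*[left-handed substrate] forward; the back reaction follows from the equilibrium constant (k = 1.88 M⁻¹ min⁻¹)
    partner → decomposed reagent (k = 7.48 × 10⁻⁴ min⁻¹)
    gas ⇌ partner, rate k5*(csat - [partner]) (kL = 0.0272 min⁻¹)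
    left-handed product ⇌ right-handed product (k = 5.28 × 10⁻⁴ min⁻¹)

- In the flask, half of the making of left-handed product up to 30 h is done by 12.7 h, so the median age of that product is 17.3 h, longer than the halving time of 11.7 h, and the erosion constant over that age leaves 35.7% against the 39.9% found. The neighbour flask with 4.8 mol% of free catalyst and a yield of 35.6% is the second test: the constant at a mean age of 15.0 h gives 41.0%, and that neighbour flask shows 42.3%.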